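**Plan**

1. The target is read as (4S,5R)-4,5-cis-dihydroxy-5-[(1S)-1-acetoxypentadecyl]cyclopent-2-en-1-one. Ring atoms C1(=O), C2=C3, C4, C5 and side-chain atoms C1′–C15′ serve as locants throughout; systematic names use fused-ring locants.
2. The retrosynthesis cuts, in order: the isopropylidene ketal over O4/O5 and the O1′ acetate; the C(sp3)–C(sp3) bond C7′–C8′, giving 1-bromooctane and a side chain ending in the vinyl group C6′=C7′; the aldol bond C5–C1′, giving a cyclopentenone acetonide and hept-6-enal.
3. Forward, the five-membered ring is bought intact and never rebuilt. An aldol joins C5–C1′, a one-flask 9-BBN reduction/hydroboration/alkyl–alkyl Suzuki–Miyaura coupling joins C7′–C8′, and MnO2 oxidation, acetylation and ketal hydrolysis finish the route.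
4. Stereochemistry: C4 is bought with enone 1. C5 is relayed from it through the cis-fused dioxolane, since the aldehyde can only enter on the convex face. C1′ comes from the chair aldol transition state, and no later step touches the three centres.
5. The feature that makes the key event possible: every π-bond of the target lies in the ring (C1=O and C2=C3, the latter 1,2-disubstituted and flanked by the oxygenated C1 and C4), and the chain beyond C1′ is a bare alkane. The C6′=C7′ vinyl group of the precursor is therefore the only monosubstituted alkene, and one borane can pick it out while also parking C1=O as an allylic borinate.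

Key step: step 2

Assumption: enone 1 and hept-6-enal 2 are taken as catalogue chemicals (both antipodes of the enone are listed; 2 is otherwise one oxidation away from hept-6-en-1-ol).

**Step 1**
Reactants: 1 (3aS,6aS)-2,2-dimethyl-3a,6a-dihydro-4H-cyclopenta[d][1,3]dioxol-4-one; 2 hept-6-enal
Product: 4 (3aS,6aS)-3a-[(1S)-1-hydroxyhept-6-en-1-yl]-2,2-dimethyl-3a,6a-dihydro-4H-cyclopenta[d][1,3]dioxol-4-one, via lithium enolate 3 (not isolated)
Conditions: LDA (1.05 equiv), THF, −78 °C; then 2, −78 °C; AcOH/THF quench at −78 °C
Reagents that add atoms: none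
Why: LDA removes the only α′-hydrogen (C5–H; C2 is vinylic) to give the cross-conjugated enolate 3, which at −78 °C should add to the aldehyde in a lithium aldol reaction faster than it expels the C4 alkoxide; the new C5–C1′ bond can only form on the convex face because the dioxolane must stay cis-fused, which fixes C5, and a Zimmerman–Traxler chair with the aldehyde chain equatorial places C1′–OH syn to C5–O (the substituent cis to OLi), which is the (1′S) adduct, to be freed from any C1′ epimer by chromatography.

**Step 2**
Reactants: 4 aldol adduct; 5 1-bromooctane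
Product: 7 (3aR,6aS)-3a-[(1S)-1-hydroxypentadecyl]-2,2-dimethyl-3a,6a-dihydro-4H-cyclopenta[d][1,3]dioxol-4-ol (both epimers at the ring carbinol C1), via tris(9-BBN) adduct 6 (not isolated)
Conditions: 9-BBN-H dimer (3.5 equiv B–H), THF, 0 °C → rt; then 5 (1.5 equiv), Pd(OAc)2 (5 mol %), PCy3 (10 mol %), K3PO4·H2O (4 equiv), THF, rt; aqueous work-up
Reagents that add atoms: none
Why: 9-BBN-H does three things to 4 in one flask: it borylates C1′–OH, reduces the C1 enone carbonyl 1,2 to the allylic borinate (its usual behaviour with cyclopentenones), and adds anti-Markovnikov across C6′=C7′ through the four-centre transition state, giving the primary C7′–B bond of 6. Pd(0)/PCy3 then inserts into the C8′–Br bond of 5 by SN2-type oxidative addition, the hydroxide-activated borate transfers only its primary alkyl group (the secondary B–C bonds of the bicycle and the B–O bonds do not transmetalate), and C(sp3)–C(sp3) reductive elimination from the bulky electron-rich phosphine complex should outrun β-hydride elimination, forming C7′–C8′ directly at the alkane oxidation level; work-up hydrolyses the two B–O bonds. The closest known reaction type is the B-alkyl Suzuki–Miyaura coupling of alkyl-9-BBN reagents with primary alkyl bromides that carry β-hydrogens. No ring is closed, and the only new stereocentre is the C1 carbinol, formed without control and erased in step 3, while C4, C5 and C1′ are untouched. The step needs chemoselectivity between two alkenes, and the substrate secures it: the side-chain vinyl group is the only monosubstituted alkene, whereas the ring C2=C3 bond is 1,2-disubstituted and flanked by two oxygenated carbons, so 9-BBN should leave it alone, and because no olefin is created in the chain no hydrogenation, which the ring alkene could not survive, is needed. Parking the ketone as a borinate also removes the Michael acceptor and the retro-aldol pathway during the basic coupling.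

**Step 3**
Reactants: 7 allylic diol
Product: 8 (3aS,6aS)-3a-[(1S)-1-hydroxypentadecyl]-2,2-dimethyl-3a,6a-dihydro-4H-cyclopenta[d][1,3]dioxol-4-one
Conditions: activated MnO2 (20 equiv), CH2Cl2, rt
Reagents that add atoms: none
Why: MnO2 is a chemoselective allylic oxidant, so both C1 epimers should converge on the enone while the saturated, hindered C1′–OH is left alone.

**Step 4**
Reactants: 8 hydroxy enone
Product: 9 (1S)-1-[(3aS,6aS)-2,2-dimethyl-4-oxo-4,6a-dihydro-3aH-cyclopenta[d][1,3]dioxol-3a-yl]pentadecyl acetate
Conditions: Ac2O, DMAP (cat.), pyridine, CH2Cl2, 0 °C → rt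
Reagents that add atoms: acetic anhydride, CC(=O)OC(C)=O
Why: C1′–OH is the only free hydroxyl, so DMAP-catalysed acylation should give the acetate with retention; C5 is quaternary, so neither β-elimination nor epimerisation can occur.

**Step 5**
Reactants: 9 acetonide acetate
Product: 10 (1S)-1-[(1R,5S)-1,5-dihydroxy-2-oxocyclopent-3-en-1-yl]pentadecyl acetate (the target)
Conditions: TFA/H2O (9:1), 0 °C → rt
Reagents that add atoms: none
Why: acid-catalysed ketal hydrolysis proceeds through the oxocarbenium ion at the acetal carbon, so no C4–O or C5–O bond is broken and both centres keep their configuration, while the secondary acetate should survive cold aqueous TFA.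

**Compound list**

1 | (3aS,6aS)-2,2-dimethyl-3a,6a-dihydro-4H-cyclopenta[d][1,3]dioxol-4-one | O=C1C=C[C@@H]2OC(C)(C)O[C@H]12 | starting material
2 | hept-6-enal | C=CCCCCC=O | starting material
3 | lithium (6aS)-2,2-dimethyl-6aH-cyclopenta[d][1,3]dioxol-4-olate (α′-enolate of 1) | [Li]OC1=C2OC(C)(C)O[C@H]2C=C1 | intermediate
4 | (3aS,6aS)-3a-[(1S)-1-hydroxyhept-6-en-1-yl]-2,2-dimethyl-3a,6a-dihydro-4H-cyclopenta[d][1,3]dioxol-4-one | C=CCCCC[C@H](O)[C@@]1(OC2(C)C)C(=O)C=C[C@@H]1O2 | intermediate
5 | 1-bromooctane | CCCCCCCCBr | starting material
6 | tris(9-BBN) adduct: 4 after 1,2-reduction of C1=O, with 9-borabicyclo[3.3.1]nonan-9-yl on O1, on O1′ and on C7′ (C1 epimers) | C(B1C2CCCC1CCC2)CCCCC[C@H](OB1C2CCCC1CCC2)[C@@]1(OC2(C)C)C(OB3C4CCCC3CCC4)C=C[C@@H]1O2 | intermediate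
7 | (3aR,6aS)-3a-[(1S)-1-hydroxypentadecyl]-2,2-dimethyl-3a,6a-dihydro-4H-cyclopenta[d][1,3]dioxol-4-ol (both epimers at the ring carbinol) | CCCCCCCCCCCCCC[C@H](O)[C@@]1(OC2(C)C)C(O)C=C[C@@H]1O2 | intermediate
8 | (3aS,6aS)-3a-[(1S)-1-hydroxypentadecyl]-2,2-dimethyl-3a,6a-dihydro-4H-cyclopenta[d][1,3]dioxol-4-one | CCCCCCCCCCCCCC[C@H](O)[C@@]1(OC2(C)C)C(=O)C=C[C@@H]1O2 | intermediate
9 | (1S)-1-[(3aS,6aS)-2,2-dimethyl-4-oxo-4,6a-dihydro-3aH-cyclopenta[d][1,3]dioxol-3a-yl]pentadecyl acetate | CCCCCCCCCCCCCC[C@H](OC(C)=O)[C@@]1(OC2(C)C)C(=O)C=C[C@@H]1O2 | intermediate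
10 | (1S)-1-[(1R,5S)-1,5-dihydroxy-2-oxocyclopent-3-en-1-yl]pentadecyl acetate | CCCCCCCCCCCCCC[C@H](OC(C)=O)[C@@]1(O)C(=O)C=C[C@@H]1O | target

Total steps: 5. Longest linear sequence: 5 (1 → 10).

**Steps most likely to fail**

Step 2. The carbonyl reduction by the bulky borane may stay incomplete next to the quaternary C5, leaving a Michael acceptor in the basic palladium stage. Palladium may also ionise the allylic borinate, and β-hydride elimination or protodeboronation may erode the coupling. The fallback makes the same C7′–C8′ bond as an olefin and deliberately sacrifices and rebuilds the enone. It sets out from 1: the aldol of step 1 is run with oct-7-enal to give the homologous adduct F1, which is acetylated (Ac2O, DMAP, pyridine) to the acetate F2. Cross-metathesis with excess non-1-ene (second-generation Grubbs catalyst, CH2Cl2, 40 °C) should give the C7′=C8′ olefin F3 as an E/Z mixture. Hydrogenation (H2, Pd/C, EtOAc) saturates both the chain and the ring double bond to the cyclopentanone F4. Soft enolisation (TMSOTf, Et3N) can only go toward C2 and gives the silyl enol ether F5, and Saegusa–Ito oxidation (Pd(OAc)2, MeCN) restores the enone, rejoining the route at 9.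

Step 1. The enolate may lose the C4 alkoxide (β-elimination toward a cyclopentadienone), the aldolate may revert on warming, and facial discrimination at the aldehyde carbonyl may be weak, giving C1′ epimers. The fallback sets C1′ by reagent control instead of by the aldol transition state. It sets out from 4 as the epimer mixture: Dess–Martin oxidation gives the non-enolisable β-diketone F6. Corey–Bakshi–Shibata reduction with the (R)-oxazaborolidine and catecholborane (toluene, −78 °C; BH3 is avoided because of the vinyl group) should reduce both carbonyls. The side-chain ketone sits between the quaternary C5 (large) and the CH2 chain (small) and should give the (1′S)-alcohol, so the product is the allylic diol F7. F7 enters the hydroboration/coupling of step 2 with one equivalent of borane less and rejoins the route at 7.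

Step 5. The acetyl group may migrate from O1′ to O4 or O5 during the acidic hydrolysis, or the cis-fused ketal may need acid strong enough to degrade the 4-hydroxy enone. The fallback removes the ketal before any ester is present and installs the acetate by selective deacylation. It sets out from 8: TFA/H2O gives the triol F8, and Ac2O/pyridine acetylates both secondary hydroxyls to the 4,1′-diacetate F9 (the tertiary C5–OH does not react and, C5 being quaternary, the 4-acetoxy enone cannot eliminate). A lipase (Candida antarctica lipase B, pH 7 buffer/MTBE) should then hydrolyse the ring 4-acetate, since 4-acyloxycyclopent-2-enones are standard lipase substrates, but not the hindered side-chain ester, giving 10 under neutral conditions.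

**Further compounds**

F1 | step 2 | oct-7-enal aldol adduct, the one-carbon homologue of 4 with a (1S)-1-hydroxyoct-7-en-1-yl chain | C=CCCCCC[C@H](O)[C@@]1(OC2(C)C)C(=O)C=C[C@@H]1O2
F2 | step 2 | O1′-acetate of F1 | C=CCCCCC[C@H](OC(C)=O)[C@@]1(OC2(C)C)C(=O)C=C[C@@H]1O2
F3 | step 2 | 7′,8′-didehydro derivative of 9 (pentadec-7-enyl chain, E/Z mixture) | CCCCCCCC=CCCCCC[C@H](OC(C)=O)[C@@]1(OC2(C)C)C(=O)C=C[C@@H]1O2
F4 | step 2 | 2,3-dihydro derivative of 9 (saturated cyclopentanone acetonide acetate) | CCCCCCCCCCCCCC[C@H](OC(C)=O)[C@@]1(OC2(C)C)C(=O)CC[C@@H]1O2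
F5 | step 2 | trimethylsilyl enol ether of F4 (C1=C2) | CCCCCCCCCCCCCC[C@H](OC(C)=O)[C@@]1(OC2(C)C)C(O[Si](C)(C)C)=CC[C@@H]1O2
F6 | step 1 | 1′-oxo derivative of 4 (3a-hept-6-enoyl enone acetonide) | C=CCCCCC(=O)[C@@]1(OC2(C)C)C(=O)C=C[C@@H]1O2
F7 | step 1 | (3aR,6aS)-3a-[(1S)-1-hydroxyhept-6-en-1-yl]-2,2-dimethyl-3a,6a-dihydro-4H-cyclopenta[d][1,3]dioxol-4-ol (ring carbinol epimers) | C=CCCCC[C@H](O)[C@@]1(OC2(C)C)C(O)C=C[C@@H]1O2
F8 | step 5 | (4S,5S)-4,5-dihydroxy-5-[(1S)-1-hydroxypentadecyl]cyclopent-2-en-1-one (de-acetyl target) | CCCCCCCCCCCCCC[C@H](O)[C@@]1(O)C(=O)C=C[C@@H]1O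
F9 | step 5 | 4-O-acetyl derivative of the target (4,1′-diacetate) | CCCCCCCCCCCCCC[C@H](OC(C)=O)[C@@]1(O)C(=O)C=C[C@@H]1OC(C)=O
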